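Retrosynthesis: the methyl ester C-O bond is cut first (back to a dihydrocoumarin lactone on O7), then the C8-CH(n-Pr) bond (arylation of (E)-hex-2-enal), the C6-CH2 bond of the prenyl group (sigmatropic transfer from O5), C3-C4 of ring B, and last the O1-C2 ether bond.
Enabling feature: in ring B (O1, C2, C3, C4, C4a, C8a) the C3 methyl is alpha to the C4 ketone and C2 sits on O1, so C3 with its methyl is the vinyl group of an O1-bound but-3-en-2-yl ether and C4 is a formyl carbon on C4a.
Forward order: bis-MOM phloroglucinaldehyde, aryl allyl ether, ring B by carbene-catalysed hydroacylation, prenyl transfer to C6, C8 side chain closed as a lactol ring on O7, lactone, ring-opened methyl ester.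
Stereochemistry: C2 from (R)-but-3-en-2-ol with Mitsunobu inversion; C3 by the cyclisation and equilibration to trans; the R benzylic centre from an (S)-prolinol silyl ether iminium catalyst.

Key step: step 3

Remark: the hemiacetal carbon of the lactol formed in step 8 is expected as a mixture of epimers and is left undefined, because step 9 removes it; enantiopure (R)-but-3-en-2-ol is taken as commercial.

Step 1
Reactants: 1 2,4,6-trihydroxybenzaldehyde
Product: 2 2-hydroxy-4,6-bis(methoxymethoxy)benzaldehyde
Conditions: MOMCl (2.1 equiv), i-Pr2NEt (2.5 equiv), CH2Cl2, 0 °C to rt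
Reagents that add atoms: chloromethyl methyl ether, COCCl
Why: O-alkylation (MOM protection) takes the para hydroxyl and one ortho hydroxyl, while the last ortho hydroxyl is held in a hydrogen bond to the formyl group and should stay free with two equivalents of reagent.

Step 2
Reactants: 2 2-hydroxy-4,6-bis(methoxymethoxy)benzaldehyde; 3 (R)-but-3-en-2-ol
Product: 4 2-[(2S)-but-3-en-2-yloxy]-4,6-bis(methoxymethoxy)benzaldehyde
Conditions: PPh3, DIAD, THF, 0 °C to rt
Reagents that add atoms: none
Why: Mitsunobu etherification, in which the acidic salicylaldehyde-type phenol displaces the activated secondary allylic alcohol by SN2 with inversion, so the R alcohol should give the S ether carbon that becomes C2.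

Step 3
Reactants: 4 2-[(2S)-but-3-en-2-yloxy]-4,6-bis(methoxymethoxy)benzaldehyde
Product: 5 (2S,3S)-5,7-bis(methoxymethoxy)-2,3-dimethylchroman-4-one
Conditions: 2-mesityl-6,7-dihydro-5H-pyrrolo[2,1-c][1,2,4]triazol-2-ium chloride (20 mol%), DBU (15 mol%), 1,4-dioxane, 100 °C
Reagents that add atoms: none
Why: The triazolylidene adds to the formyl group and proton transfer gives the Breslow intermediate; its enol O-H hydrogen is then handed to the terminal alkene carbon while the acyl carbon bonds to the internal one in a single ene-like (Conia-ene-type) transition state with uneven bond formation, after which the carbene leaves the ketone. The closest known reaction is the N-heterocyclic carbene-catalysed intramolecular hydroacylation of unactivated alkenes in 2-allyloxybenzaldehydes, applied here to an alpha-branched ether and a 2,6-dioxygenated aldehyde. Ring B closes in the 6-exo-trig mode through the new C3-C4 bond, and the former =CH2 becomes the C3 methyl. C2 is carried unchanged from 4; the new C3 centre should be set by a half-chair transition state with the C2 methyl pseudo-equatorial and, being alpha to the ketone, should be corrected by the amidine base to the diequatorial trans (2S,3S) isomer. The step needs hydroacylation to win over benzoin coupling and over [3,3] shift of the allyl aryl ether, and it needs C2 to survive; two ortho alkoxy groups block benzoin coupling, the temperature is kept below that of the aryl ether rearrangement, and base is kept below the azolium loading so that no retro-oxa-Michael opening occurs.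

Step 4
Reactants: 5 (2S,3S)-5,7-bis(methoxymethoxy)-2,3-dimethylchroman-4-one
Product: 6 (2S,3S)-5-hydroxy-7-(methoxymethoxy)-2,3-dimethylchroman-4-one
Conditions: HCl (cat.), MeOH/CH2Cl2, 0 °C to rt
Reagents that add atoms: none
Why: Carbonyl-assisted acetal methanolysis, in which the MOM ether peri to the C4 carbonyl is activated by the neighbouring carbonyl and releases a hydrogen-bonded phenol, so it should cleave well before the unassisted 7-O-MOM ether.

Step 5
Reactants: 6 (2S,3S)-5-hydroxy-7-(methoxymethoxy)-2,3-dimethylchroman-4-one; 7 3-chloro-3-methylbut-1-yne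
Product: 8 (2S,3S)-7-(methoxymethoxy)-2,3-dimethyl-5-[(2-methylbut-3-yn-2-yl)oxy]chroman-4-one
Conditions: DBU, CuCl2 (1 mol%), MeCN, 0 °C to rt
Reagents that add atoms: none
Why: Copper-catalysed propargylic etherification, in which a copper acetylide/allenylidene electrophile is captured at its tertiary carbon by the DBU-generated 5-phenoxide, the only free oxygen nucleophile in 6.

Step 6
Reactants: 8 (2S,3S)-7-(methoxymethoxy)-2,3-dimethyl-5-[(2-methylbut-3-yn-2-yl)oxy]chroman-4-one
Product: 10 (2S,3S)-5-hydroxy-7-(methoxymethoxy)-2,3-dimethyl-6-(3-methylbut-2-en-1-yl)chroman-4-one, via 5-O-(2-methylbut-3-en-2-yl) ether 9 (not isolated)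
Conditions: H2 (1 atm), Pd/CaCO3 poisoned with Pb(OAc)2, quinoline, toluene, rt; filter; filtrate at 110 °C
Reagents that add atoms: none
Why: Semi-hydrogenation of the terminal alkyne stops at the alkene, and the 1,1-dimethylallyl aryl ether then undergoes aromatic Claisen ([3,3]) rearrangement to C6, the only free ortho position of O5, which delivers the linear prenyl group and restores the chelated 5-OH on tautomerisation.

Step 7
Reactants: 10 (2S,3S)-5-hydroxy-7-(methoxymethoxy)-2,3-dimethyl-6-(3-methylbut-2-en-1-yl)chroman-4-one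
Product: 11 (2S,3S)-5,7-dihydroxy-2,3-dimethyl-6-(3-methylbut-2-en-1-yl)chroman-4-one
Conditions: HCl (1 M), MeOH, rt to 40 °C
Reagents that add atoms: none
Why: Acid-catalysed acetal methanolysis (MOM removal) under dilute acid, conditions that ortho-prenylphenols normally tolerate without cyclisation to a chroman.

Step 8
Reactants: 11 (2S,3S)-5,7-dihydroxy-2,3-dimethyl-6-(3-methylbut-2-en-1-yl)chroman-4-one; 12 (E)-hex-2-enal
Product: 14 (2S,3S,10R)-5,8-dihydroxy-2,3-dimethyl-6-(3-methylbut-2-en-1-yl)-10-propyl-2,3,9,10-tetrahydro-4H,8H-pyrano[2,3-f]chromen-4-one, via 3-arylhexanal 13 (not isolated)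
Conditions: (S)-2-[diphenyl(trimethylsilyloxy)methyl]pyrrolidine (20 mol%), PhCO2H (20 mol%), toluene, 0 °C to rt
Reagents that add atoms: none
Why: Iminium-catalysed enantioselective Friedel-Crafts alkylation/hemiacetalisation of an electron-rich phenol with an enal, in which C8 (the only unsubstituted ring carbon, flanked by O7 and O1 and para to O5) adds to the beta-carbon of the (E)-iminium ion on the face not shielded by the diphenyl(silyloxy)methyl group, which should give the R benzylic centre, and O7 traps the aldehyde as the lactol ring O7-CH(OH)-CH2-CH(n-Pr)-C8 (chromanone numbering).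

Step 9
Reactants: 14 (2S,3S,10R)-5,8-dihydroxy-2,3-dimethyl-6-(3-methylbut-2-en-1-yl)-10-propyl-2,3,9,10-tetrahydro-4H,8H-pyrano[2,3-f]chromen-4-one
Product: 15 (2S,3S,10R)-5-hydroxy-2,3-dimethyl-6-(3-methylbut-2-en-1-yl)-10-propyl-2,3,9,10-tetrahydro-4H,8H-pyrano[2,3-f]chromene-4,8-dione
Conditions: Dess-Martin periodinane, CH2Cl2, 0 °C to rt
Reagents that add atoms: none
Why: Dess-Martin oxidation of a lactol to the lactone (here a 4-propyl-3,4-dihydrocoumarin on O7/C8) under near-neutral conditions that should leave the prenyl alkene and the hydrogen-bonded 5-OH untouched.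

Step 10
Reactants: 15 (2S,3S,10R)-5-hydroxy-2,3-dimethyl-6-(3-methylbut-2-en-1-yl)-10-propyl-2,3,9,10-tetrahydro-4H,8H-pyrano[2,3-f]chromene-4,8-dione
Product: 16 methyl (3R)-3-[(2S,3S)-5,7-dihydroxy-2,3-dimethyl-6-(3-methylbut-2-en-1-yl)-4-oxochroman-8-yl]hexanoate
Conditions: Et3N (0.2 equiv), MeOH, 0 °C to rt
Reagents that add atoms: methanol, CO
Why: Base-catalysed transesterification (lactone methanolysis) of an activated aryl ester whose acidic 7-phenol is a good leaving group, so a weak amine base should suffice and C2, C3 and the benzylic centre are not touched.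

Compound list
1 | 2,4,6-trihydroxybenzaldehyde | O=Cc1c(O)cc(O)cc1O | starting material
2 | 2-hydroxy-4,6-bis(methoxymethoxy)benzaldehyde | O=Cc1c(O)cc(OCOC)cc1OCOC | intermediate
3 | (R)-but-3-en-2-ol | C[C@@H](O)C=C | starting material
4 | 2-[(2S)-but-3-en-2-yloxy]-4,6-bis(methoxymethoxy)benzaldehyde | O=Cc1c(OCOC)cc(OCOC)cc1O[C@@H](C)C=C | intermediate
5 | (2S,3S)-5,7-bis(methoxymethoxy)-2,3-dimethylchroman-4-one | COCOc1cc(OCOC)c2c(c1)O[C@@H](C)[C@H](C)C2=O | intermediate
6 | (2S,3S)-5-hydroxy-7-(methoxymethoxy)-2,3-dimethylchroman-4-one | COCOc1cc(O)c2c(c1)O[C@@H](C)[C@H](C)C2=O | intermediate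
7 | 3-chloro-3-methylbut-1-yne | CC(C)(Cl)C#C | starting material
8 | (2S,3S)-7-(methoxymethoxy)-2,3-dimethyl-5-[(2-methylbut-3-yn-2-yl)oxy]chroman-4-one | COCOc1cc(OC(C)(C)C#C)c2c(c1)O[C@@H](C)[C@H](C)C2=O | intermediate
9 | (2S,3S)-7-(methoxymethoxy)-2,3-dimethyl-5-[(2-methylbut-3-en-2-yl)oxy]chroman-4-one | COCOc1cc(OC(C)(C)C=C)c2c(c1)O[C@@H](C)[C@H](C)C2=O | intermediate
10 | (2S,3S)-5-hydroxy-7-(methoxymethoxy)-2,3-dimethyl-6-(3-methylbut-2-en-1-yl)chroman-4-one | COCOc1c(CC=C(C)C)c(O)c2c(c1)O[C@@H](C)[C@H](C)C2=O | intermediate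
11 | (2S,3S)-5,7-dihydroxy-2,3-dimethyl-6-(3-methylbut-2-en-1-yl)chroman-4-one | Oc1c(CC=C(C)C)c(O)c2c(c1)O[C@@H](C)[C@H](C)C2=O | intermediate
12 | (E)-hex-2-enal | CCC/C=C/C=O | starting material
13 | (3R)-3-[(2S,3S)-5,7-dihydroxy-2,3-dimethyl-6-(3-methylbut-2-en-1-yl)-4-oxochroman-8-yl]hexanal | CCC[C@H](CC=O)c1c(O)c(CC=C(C)C)c(O)c2c1O[C@@H](C)[C@H](C)C2=O | intermediate
14 | (2S,3S,10R)-5,8-dihydroxy-2,3-dimethyl-6-(3-methylbut-2-en-1-yl)-10-propyl-2,3,9,10-tetrahydro-4H,8H-pyrano[2,3-f]chromen-4-one (lactol, hemiacetal carbon undefined) | CCC[C@@H]1CC(O)Oc2c1c1O[C@@H](C)[C@H](C)C(=O)c1c(O)c2CC=C(C)C | intermediate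
15 | (2S,3S,10R)-5-hydroxy-2,3-dimethyl-6-(3-methylbut-2-en-1-yl)-10-propyl-2,3,9,10-tetrahydro-4H,8H-pyrano[2,3-f]chromene-4,8-dione | CCC[C@@H]1CC(=O)Oc2c1c1O[C@@H](C)[C@H](C)C(=O)c1c(O)c2CC=C(C)C | intermediate
16 | methyl (3R)-3-[(2S,3S)-5,7-dihydroxy-2,3-dimethyl-6-(3-methylbut-2-en-1-yl)-4-oxochroman-8-yl]hexanoate | CCC[C@H](CC(=O)OC)c1c(O)c(CC=C(C)C)c(O)c2c1O[C@@H](C)[C@H](C)C2=O | target

Step count and risks
Total step count: 10. Longest linear sequence: 10 steps (from 1 to 16).

Steps most likely to fail: 3, 8 and 5.

Step 3. The carbene may add only slowly to the doubly ortho-oxygenated, electron-rich formyl group. The prolonged heating this forces may cause [3,3] shift or loss of the secondary allyl aryl ether, and base-induced ring opening could erase C2. The fallback forms the same C3-C4 bond by a radical chain instead of a polar carbene pathway. Starting from 4, thiol-catalysed radical hydroacylation (tert-dodecanethiol, AIBN, chlorobenzene, 80 °C) abstracts the formyl hydrogen, the aroyl radical closes 6-exo-trig onto the internal alkene carbon, and the primary radical takes hydrogen back from the thiol. A short treatment with Et3N should then equilibrate C3 to trans, and the path comes back to the route at 5. No compound outside the list is formed on this path, so its entry below is F0.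

Step 8. The acyl-deactivated ring may be too weak a nucleophile for the iminium ion. The reaction may instead divert into 1,2-addition and condensation to a 2H-chromene, or the facial selectivity may be poor. The fallback closes the ring first and sets the centre by reduction. Starting from 11, selective acylation of the non-chelated 7-OH with hex-2-ynoic acid (DCC, cat. DMAP, CH2Cl2) should give (2S,3S)-5-hydroxy-2,3-dimethyl-6-(3-methylbut-2-en-1-yl)-4-oxochroman-7-yl hex-2-ynoate F1 as the 7-O-ester. Gold-catalysed 6-endo-dig hydroarylation at C8 (Ph3PAuCl/AgSbF6, CH2Cl2, rt) should then give the 4-propylcoumarin (2S,3S)-5-hydroxy-2,3-dimethyl-6-(3-methylbut-2-en-1-yl)-10-propyl-2,3-dihydro-4H,8H-pyrano[2,3-f]chromene-4,8-dione F2 as the cyclised product. Enantioselective copper hydride 1,4-reduction (Cu(OAc)2, DTBM-SEGPHOS, (EtO)2MeSiH, t-BuOH, toluene) follows, with the ligand antipode chosen on a model 4-alkylcoumarin to give the R centre. The chelated, vinylogous-ester ketone is expected to be much less reactive than the coumarin. The path comes back to the route at 15.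

Step 5. O-alkylation of the hydrogen-bonded, peri-hindered 5-OH by the tertiary electrophile may be sluggish, so that C-alkylation or elimination of the chloride takes over. The fallback starts from 6 and uses a primary halide: prenyl bromide (K2CO3, DMF, 50 °C) should give (2S,3S)-7-(methoxymethoxy)-2,3-dimethyl-5-[(3-methylbut-2-en-1-yl)oxy]chroman-4-one F3 as the 5-O-prenyl ether. A [1,3] shift of the prenyl group from O5 to the adjacent C6, promoted by montmorillonite K10 clay (acid-treated aluminosilicate, idealised formula Al2Si4O10(OH)2·nH2O; CH2Cl2, 0 °C), then comes back to the route at 10.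

Further compounds
F0 | step 3 | none | none
F1 | step 8 | (2S,3S)-5-hydroxy-2,3-dimethyl-6-(3-methylbut-2-en-1-yl)-4-oxochroman-7-yl hex-2-ynoate | CCCC#CC(=O)Oc1c(CC=C(C)C)c(O)c2c(c1)O[C@@H](C)[C@H](C)C2=O
F2 | step 8 | (2S,3S)-5-hydroxy-2,3-dimethyl-6-(3-methylbut-2-en-1-yl)-10-propyl-2,3-dihydro-4H,8H-pyrano[2,3-f]chromene-4,8-dione | CCCC1=CC(=O)Oc2c1c1O[C@@H](C)[C@H](C)C(=O)c1c(O)c2CC=C(C)C
F3 | step 5 | (2S,3S)-7-(methoxymethoxy)-2,3-dimethyl-5-[(3-methylbut-2-en-1-yl)oxy]chroman-4-one | COCOc1cc(OCC=C(C)C)c2c(c1)O[C@@H](C)[C@H](C)C2=O
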